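## Retrosynthetic overview

- The phenol is freed last from its isobutyrate. The (S)-2-methylbutanoate, whose stereocentre is bought, goes onto the arm that is unveiled last.
- That arm comes from C4 of an L-glycerate acetonide. Glycol fission and reduction erase this controlling stereocentre once it has set the carbinol.
- The quaternary carbinol comes from a chelation-controlled hydroxymethyl-Grignard addition to an α-alkoxy o-hydroxyaryl ketone (1,2-induction from the glycerate centre).
- The aryl–C(carbinol) bond comes from a photo-Fries rearrangement of m-cresyl L-glycerate acetonide, the key step and new on this substrate class.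
- No ring is built. The arene is bought as m-cresol, and the dioxolane comes with the glycerate and is cleaved in step 5.

Assumption: (4S)-2,2-dimethyl-1,3-dioxolane-4-carboxylic acid (L-glyceric acid acetonide, sold as the acid and as its methyl ester) is taken as a purchasable chiral-pool material.

## Route

Step 1
Reactants: 1 m-cresol (3-methylphenol); 2 (4S)-2,2-dimethyl-1,3-dioxolane-4-carboxylic acid
Product: 3 3-methylphenyl (4S)-2,2-dimethyl-1,3-dioxolane-4-carboxylate
Conditions: DCC, DMAP (cat.), CH2Cl2, 0 °C → rt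
Reagents that add atoms: none
Why: Steglich esterification of a phenol; at 0 °C with only catalytic DMAP the activated α-alkoxy acid is not enolised, so C4 stays (S).

Step 2
Reactants: 3 3-methylphenyl (4S)-2,2-dimethyl-1,3-dioxolane-4-carboxylate
Product: 5 [(4S)-2,2-dimethyl-1,3-dioxolan-4-yl](2-hydroxy-4-methylphenyl)methanone, via ortho-acyl dienone 4 (not isolated)
Conditions: hν (254 nm, flow coil), degassed cyclohexane (0.02 M), rt, to about 70% conversion
Reagents that add atoms: none
Why: Proposed new method: a photo-Fries rearrangement of an aryl ester whose acyl group is an enantiopure α,β-dialkoxy (glycerate) unit, in which singlet homolysis of the ArO–C(O) bond gives a caged aryloxyl/acyl radical pair that recombines at the free ortho carbon para to the methyl group to give dienone 4, which tautomerises to the hydrogen-bonded ketone 5; C4 is not the radical centre (σ-acyl radical), cage recombination (about 10^10 s^-1) should outrun decarbonylation of the α-alkoxyacyl radical (about 10^5–10^6 s^-1), and 5 is shielded from further photochemistry by excited-state proton transfer; the closest known reaction type is the photo-Fries rearrangement of simple aryl alkanoates such as m-tolyl acetate.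

Step 3
Reactants: 5 [(4S)-2,2-dimethyl-1,3-dioxolan-4-yl](2-hydroxy-4-methylphenyl)methanone
Product: 7 (1S)-1-[(4S)-2,2-dimethyl-1,3-dioxolan-4-yl]-1-(2-hydroxy-4-methylphenyl)ethane-1,2-diol, via β-hydroxysilane 6 (not isolated)
Conditions: MgBr2·OEt2, CH2Cl2, −78 °C; iPrOMe2SiCH2MgCl (3.5 equiv, THF), −78 → 0 °C; then H2O2, KF, KHCO3, THF/MeOH, rt
Reagents that add atoms: [dimethyl(propan-2-yloxy)silyl]methylmagnesium chloride, CC(C)O[Si](C)(C)C[Mg]Cl; hydrogen peroxide, OO
Why: Cram-chelate-controlled Grignard addition (Tamao nucleophilic hydroxymethylation, then Tamao–Kumada oxidation): magnesium held by the phenoxide, the carbonyl oxygen and the dioxolane α-oxygen fixes C=O syn to C4–O, so the reagent enters from the C4–H face, away from the ring CH2, and sets the quaternary carbinol as (1S).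

Step 4
Reactants: 7 (1S)-1-[(4S)-2,2-dimethyl-1,3-dioxolan-4-yl]-1-(2-hydroxy-4-methylphenyl)ethane-1,2-diol
Product: 8 (2S)-2-[(4S)-2,2-dimethyl-1,3-dioxolan-4-yl]-2-hydroxy-2-[4-methyl-2-(2-methylpropanoyloxy)phenyl]ethyl 2-methylpropanoate
Conditions: iPrCOCl (2.3 equiv), pyridine, DMAP (cat.), CH2Cl2, 0 °C
Reagents that add atoms: isobutyryl chloride (2-methylpropanoyl chloride), CC(C)C(Cl)=O
Why: Pyridine/DMAP acylation of the phenol and the primary alcohol while the hindered tertiary benzylic OH stays free; the aryl ester also masks the o-hydroxybenzyl alcohol against periodate (Adler–Becker oxidation) in the next step, and no stereocentre is touched.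

Step 5
Reactants: 8 (2S)-2-[(4S)-2,2-dimethyl-1,3-dioxolan-4-yl]-2-hydroxy-2-[4-methyl-2-(2-methylpropanoyloxy)phenyl]ethyl 2-methylpropanoate
Product: 10 (2R)-2,3-dihydroxy-2-[4-methyl-2-(2-methylpropanoyloxy)phenyl]propyl 2-methylpropanoate, via α-hydroxy aldehyde 9 (not isolated)
Conditions: H5IO6 (1.15 equiv), EtOAc, 0 °C → rt; filter; then NaBH(OAc)3, AcOH, 0 °C
Reagents that add atoms: none
Why: Periodic acid hydrolyses the terminal acetonide and cleaves the freed 1,2-diol (Malaprade glycol fission), turning the former controlling stereocentre into the aldehyde carbon of 9, which NaBH(OAc)3 reduces under non-basic conditions so the isobutyrate cannot migrate between the two arms; the quaternary centre is untouched and its descriptor changes from S to R only because the CIP priorities change.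

Step 6
Reactants: 10 (2R)-2,3-dihydroxy-2-[4-methyl-2-(2-methylpropanoyloxy)phenyl]propyl 2-methylpropanoate; 11 (2S)-2-methylbutanoic acid
Product: 12 (2S)-2-hydroxy-2-[4-methyl-2-(2-methylpropanoyloxy)phenyl]-3-(2-methylpropanoyloxy)propyl (2S)-2-methylbutanoate
Conditions: DCC, DMAP (cat.), CH2Cl2, 0 °C
Reagents that add atoms: none
Why: Steglich esterification of the only unhindered hydroxyl (the tertiary OH does not react); at 0 °C without a strong base the α-centre of the purchased acid is not epimerised, and any carbinol epimer is now a separable diastereomer.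

Step 7
Reactants: 12 (2S)-2-hydroxy-2-[4-methyl-2-(2-methylpropanoyloxy)phenyl]-3-(2-methylpropanoyloxy)propyl (2S)-2-methylbutanoate
Product: 13 (2S)-2-hydroxy-2-(2-hydroxy-4-methylphenyl)-3-(2-methylpropanoyloxy)propyl (2S)-2-methylbutanoate
Conditions: pyrrolidine (2 equiv), THF, 0 °C
Reagents that add atoms: none
Why: Chemoselective aminolysis, since an aryl ester is cleaved by a secondary amine far faster than the two α-branched primary alkyl esters, so the phenol is freed while both esters and both stereocentres stay.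

## Compound list

1 | m-cresol (3-methylphenol) | Cc1cccc(O)c1 | starting material
2 | (4S)-2,2-dimethyl-1,3-dioxolane-4-carboxylic acid | OC(=O)[C@@H]1COC(C)(C)O1 | starting material
3 | 3-methylphenyl (4S)-2,2-dimethyl-1,3-dioxolane-4-carboxylate | Cc1cccc(OC(=O)[C@@H]2COC(C)(C)O2)c1 | intermediate
4 | 6-[(4S)-2,2-dimethyl-1,3-dioxolane-4-carbonyl]-3-methylcyclohexa-2,4-dien-1-one (both C6 epimers) | O=C1C=C(C)C=CC1C(=O)[C@@H]1COC(C)(C)O1 | intermediate
5 | [(4S)-2,2-dimethyl-1,3-dioxolan-4-yl](2-hydroxy-4-methylphenyl)methanone | Cc1ccc(C(=O)[C@@H]2COC(C)(C)O2)c(O)c1 | intermediate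
6 | (1R)-1-[(4S)-2,2-dimethyl-1,3-dioxolan-4-yl]-2-[dimethyl(propan-2-yloxy)silyl]-1-(2-hydroxy-4-methylphenyl)ethan-1-ol | CC(C)O[Si](C)(C)C[C@@](O)(c1ccc(C)cc1O)[C@@H]1COC(C)(C)O1 | intermediate
7 | (1S)-1-[(4S)-2,2-dimethyl-1,3-dioxolan-4-yl]-1-(2-hydroxy-4-methylphenyl)ethane-1,2-diol | OC[C@@](O)(c1ccc(C)cc1O)[C@@H]1COC(C)(C)O1 | intermediate
8 | (2S)-2-[(4S)-2,2-dimethyl-1,3-dioxolan-4-yl]-2-hydroxy-2-[4-methyl-2-(2-methylpropanoyloxy)phenyl]ethyl 2-methylpropanoate | CC(C)C(=O)OC[C@@](O)(c1ccc(C)cc1OC(=O)C(C)C)[C@@H]1COC(C)(C)O1 | intermediate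
9 | (2S)-2-hydroxy-2-[4-methyl-2-(2-methylpropanoyloxy)phenyl]-3-oxopropyl 2-methylpropanoate | CC(C)C(=O)OC[C@@](O)(c1ccc(C)cc1OC(=O)C(C)C)C=O | intermediate
10 | (2R)-2,3-dihydroxy-2-[4-methyl-2-(2-methylpropanoyloxy)phenyl]propyl 2-methylpropanoate | CC(C)C(=O)OC[C@@](O)(c1ccc(C)cc1OC(=O)C(C)C)CO | intermediate
11 | (2S)-2-methylbutanoic acid | CC[C@H](C)C(=O)O | starting material
12 | (2S)-2-hydroxy-2-[4-methyl-2-(2-methylpropanoyloxy)phenyl]-3-(2-methylpropanoyloxy)propyl (2S)-2-methylbutanoate | CC[C@H](C)C(=O)OC[C@@](O)(COC(=O)C(C)C)c1ccc(C)cc1OC(=O)C(C)C | intermediate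
13 | (2S)-2-hydroxy-2-(2-hydroxy-4-methylphenyl)-3-(2-methylpropanoyloxy)propyl (2S)-2-methylbutanoate | CC[C@H](C)C(=O)OC[C@@](O)(COC(=O)C(C)C)c1ccc(C)cc1O | target

## Step count and risks

Total step count: 7. Longest linear sequence: 7 steps (1 or 2 to 13).

**Step 2 (proposed new step).** The risks are the para isomer and the minor 2-hydroxy-6-methylphenyl isomer, decarbonylation of the α-alkoxyacyl radical, and inner-filter slowing by 5. The enantiomeric purity of 5 must be checked. The fallback uses known chemistry, sets out from 2 and returns at 5. Acid 2 is condensed with N,O-dimethylhydroxylamine hydrochloride (DCC, N-methylmorpholine, CH2Cl2) to the Weinreb amide (4S)-N-methoxy-N,2,2-trimethyl-1,3-dioxolane-4-carboxamide F1. Purchased 2-bromo-5-methylphenol (Cc1ccc(Br)c(O)c1) is treated with two equivalents of n-BuLi (Et2O, 0 °C → rt) to give lithium 2-lithio-5-methylphenoxide F2. F2 adds to F1 at −78 °C and gives ketone 5 on NH4Cl work-up.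

**Step 3.** The sense and level of 1,2-induction are the main uncertainty (Cram chelate against Felkin–Anh). Enolisation at C4 before addition would erode the enantiomeric purity, and the β-hydroxysilane could undergo Peterson elimination. The fallback sets out from 5 and returns at 13; it exploits the fact that which arm receives which acyl group is decided only after the carbinol is made, so either epimer of the adduct converges on 13.
- If the addition is unselective or runs with the opposite sense, the epimeric diol (1R)-1-[(4S)-2,2-dimethyl-1,3-dioxolan-4-yl]-1-(2-hydroxy-4-methylphenyl)ethane-1,2-diol F3 is separated on silica.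
- F3 is acylated on the phenol and primary OH with acid 11 (2.4 equiv, DCC, DMAP) to (2R)-2-[(4S)-2,2-dimethyl-1,3-dioxolan-4-yl]-2-hydroxy-2-{4-methyl-2-[(2S)-2-methylbutanoyloxy]phenyl}ethyl (2S)-2-methylbutanoate F4.
- H5IO6 then gives the aldehyde (2R)-2-hydroxy-2-{4-methyl-2-[(2S)-2-methylbutanoyloxy]phenyl}-3-oxopropyl (2S)-2-methylbutanoate F5.
- NaBH(OAc)3 reduces it to (2S)-2,3-dihydroxy-2-{4-methyl-2-[(2S)-2-methylbutanoyloxy]phenyl}propyl (2S)-2-methylbutanoate F6.
- Isobutyryl chloride/pyridine gives (2S)-2-hydroxy-2-{4-methyl-2-[(2S)-2-methylbutanoyloxy]phenyl}-3-(2-methylpropanoyloxy)propyl (2S)-2-methylbutanoate F7.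
- Pyrrolidine frees the phenol to give 13.

**Step 5.** Periodate may also cleave the tertiary/secondary diol or the α-hydroxy aldehyde (giving the aryl ketone), and the isobutyrate may migrate to the new primary OH, which would lower the enantiomeric purity of 10. The fallback sets out from 8 and returns at 9, replacing glycol fission by olefination and ozonolysis.
- Aqueous acetic acid removes the acetonide to give (2S,3S)-2,3,4-trihydroxy-2-[4-methyl-2-(2-methylpropanoyloxy)phenyl]butyl 2-methylpropanoate F8.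
- Thiocarbonyldiimidazole closes the less hindered terminal diol to (2S)-2-hydroxy-2-[4-methyl-2-(2-methylpropanoyloxy)phenyl]-2-[(4S)-2-sulfanylidene-1,3-dioxolan-4-yl]ethyl 2-methylpropanoate F9.
- Corey–Winter olefination with 1,3-dimethyl-2-phenyl-1,3,2-diazaphospholidine (40 °C) gives (2S)-2-hydroxy-2-[4-methyl-2-(2-methylpropanoyloxy)phenyl]but-3-en-1-yl 2-methylpropanoate F10.
- Ozonolysis (O3, CH2Cl2, −78 °C; Me2S) gives aldehyde 9, which is reduced as in step 5.

## Further compounds

F1 | step 2 | (4S)-N-methoxy-N,2,2-trimethyl-1,3-dioxolane-4-carboxamide | CON(C)C(=O)[C@@H]1COC(C)(C)O1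
F2 | step 2 | lithium 2-lithio-5-methylphenoxide | [Li]Oc1cc(C)ccc1[Li]
F3 | step 3 | (1R)-1-[(4S)-2,2-dimethyl-1,3-dioxolan-4-yl]-1-(2-hydroxy-4-methylphenyl)ethane-1,2-diol | OC[C@](O)(c1ccc(C)cc1O)[C@@H]1COC(C)(C)O1
F4 | step 3 | (2R)-2-[(4S)-2,2-dimethyl-1,3-dioxolan-4-yl]-2-hydroxy-2-{4-methyl-2-[(2S)-2-methylbutanoyloxy]phenyl}ethyl (2S)-2-methylbutanoate | CC[C@H](C)C(=O)OC[C@](O)(c1ccc(C)cc1OC(=O)[C@@H](C)CC)[C@@H]1COC(C)(C)O1
F5 | step 3 | (2R)-2-hydroxy-2-{4-methyl-2-[(2S)-2-methylbutanoyloxy]phenyl}-3-oxopropyl (2S)-2-methylbutanoate | CC[C@H](C)C(=O)OC[C@](O)(c1ccc(C)cc1OC(=O)[C@@H](C)CC)C=O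
F6 | step 3 | (2S)-2,3-dihydroxy-2-{4-methyl-2-[(2S)-2-methylbutanoyloxy]phenyl}propyl (2S)-2-methylbutanoate | CC[C@H](C)C(=O)OC[C@](O)(c1ccc(C)cc1OC(=O)[C@@H](C)CC)CO
F7 | step 3 | (2S)-2-hydroxy-2-{4-methyl-2-[(2S)-2-methylbutanoyloxy]phenyl}-3-(2-methylpropanoyloxy)propyl (2S)-2-methylbutanoate | CC[C@H](C)C(=O)OC[C@@](O)(COC(=O)C(C)C)c1ccc(C)cc1OC(=O)[C@@H](C)CC
F8 | step 5 | (2S,3S)-2,3,4-trihydroxy-2-[4-methyl-2-(2-methylpropanoyloxy)phenyl]butyl 2-methylpropanoate | CC(C)C(=O)OC[C@@](O)(c1ccc(C)cc1OC(=O)C(C)C)[C@@H](O)CO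
F9 | step 5 | (2S)-2-hydroxy-2-[4-methyl-2-(2-methylpropanoyloxy)phenyl]-2-[(4S)-2-sulfanylidene-1,3-dioxolan-4-yl]ethyl 2-methylpropanoate | CC(C)C(=O)OC[C@@](O)(c1ccc(C)cc1OC(=O)C(C)C)[C@@H]1COC(=S)O1
F10 | step 5 | (2S)-2-hydroxy-2-[4-methyl-2-(2-methylpropanoyloxy)phenyl]but-3-en-1-yl 2-methylpropanoate | CC(C)C(=O)OC[C@@](O)(c1ccc(C)cc1OC(=O)C(C)C)C=C
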